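The ten-membered carbocycle is closed at C1–C2 (germacrane numbering: C1 epoxide CH, C10 epoxide C–CH3, C2 ring CH2, C3 carbinol). C2 is the α-carbon of a latent C3 enone and C1 the CH end of a latent cis C1=C10 alkene. An intramolecular palladium-catalysed α-alkenylation of a methyl-ketone enol silane by a (Z)-iodoalkene therefore forms the ring and fixes the cis ring-alkene geometry in one operation. The precursor is acyclic apart from the trans-fused α-methylene-γ-lactone (C7/C8), which acts as the turn element and already carries the C6 isobutyrate. Epoxidation and C3 reduction follow.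

Key step: step 9

Remark: germacrane numbering is used for all intermediates (C14 = methyl on C10, C15 = methyl on C4, C4=C5 the E-alkene, C6 the acyloxy carbon, C8 the carbon bearing the lactone oxygen, C11=C13 the exocyclic methylene, C12 the lactone carbonyl).
Assumption: (R)-2-vinyloxirane is taken as a commercial, enantiopure starting material.

Step 1
Reactants: 1 (R)-2-vinyloxirane; 2 lithium acetylide–ethylenediamine complex
Product: 3 (S)-hex-1-en-5-yn-3-ol
Conditions: LiC≡CH·H2NCH2CH2NH2, DMSO, 0 °C to rt; H2O
Reagents that add atoms: none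
Why: Epoxide alkynylation without Lewis acid should proceed by SN2 attack at the unhindered terminal CH2, leaving the C–O stereocentre (future C8) untouched, so the (R)-epoxide gives the (S)-alcohol (descriptor change by CIP priorities only).

Step 2
Reactants: 3 (S)-hex-1-en-5-yn-3-ol
Product: 6 (3S,5Z)-6-iodo-5-methylhexa-1,5-dien-3-ol, via E-alkenylalane 4 (not isolated), via chelated Z-alkenylalane 5 (not isolated)
Conditions: Me3Al (3 equiv), Cp2ZrCl2 (25 mol %), ClCH2CH2Cl, rt; AlCl3 (0.5 equiv), 50 °C; I2, THF, −30 to 0 °C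
Reagents that add atoms: trimethylaluminium C[Al](C)C; iodine II
Why: Negishi zirconium-catalysed methylalumination adds CH3 and Al syn across the terminal alkyne, the homopropargylic aluminium alkoxide then drives isomerisation to the six-membered O–Al chelate (anti-carbometalation), and iodinolysis with retention should give the (Z)-iodoalkene with iodine cis to C9.

Step 3
Reactants: 6 (3S,5Z)-6-iodo-5-methylhexa-1,5-dien-3-ol; 7 2-(bromomethyl)acrylic acid
Product: 9 (3S,5Z)-6-iodo-5-methylhexa-1,5-dien-3-yl 2-(bromomethyl)prop-2-enoate, via O-acylisourea 8 (not isolated)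
Conditions: DCC, DMAP (5 mol %), CH2Cl2, 0 °C
Reagents that add atoms: none
Why: Steglich esterification under near-neutral conditions with only catalytic DMAP should acylate the secondary allylic alcohol without displacing the allylic bromide or touching the carbinol stereocentre.

Step 4
Reactants: 9 (3S,5Z)-6-iodo-5-methylhexa-1,5-dien-3-yl 2-(bromomethyl)prop-2-enoate
Product: 10 (5S)-3-(bromomethyl)-5-[(2Z)-3-iodo-2-methylprop-2-en-1-yl]furan-2(5H)-one
Conditions: second-generation Grubbs catalyst (5 mol %), toluene, 80 °C, 0.01 M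
Reagents that add atoms: none
Why: Ring-closing metathesis between the vinyl group and the 1,1-disubstituted acrylate should give the butenolide with loss of ethylene, the trisubstituted iodoalkene being inert to the ruthenium carbene.

Step 5
Reactants: 11 butane-2,3-dione (4 equiv); 12 (triphenylphosphoranylidene)acetaldehyde
Product: 13 (2E)-3-methyl-4-oxopent-2-enal
Conditions: toluene, 60 °C
Reagents that add atoms: none
Why: Wittig olefination of the activated 1,2-diketone by the stabilised formyl ylide should be E-selective (acetyl and formyl trans, the future C3 and C6 across C4=C5), and excess diketone suppresses a second olefination of the product enal.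

Step 6
Reactants: 10 (5S)-3-(bromomethyl)-5-[(2Z)-3-iodo-2-methylprop-2-en-1-yl]furan-2(5H)-one; 13 (2E)-3-methyl-4-oxopent-2-enal
Product: 15 (4S,5S)-4-[(1R,2E)-1-hydroxy-3-methyl-4-oxopent-2-en-1-yl]-5-[(2Z)-3-iodo-2-methylprop-2-en-1-yl]-3-methylideneoxolan-2-one, via allylchromium dichloride 14 (not isolated)
Conditions: CrCl2 (3 equiv), THF, 0 °C to rt; H2O
Reagents that add atoms: none
Why: Nozaki–Hiyama-type Barbier allylation in which CrCl2 reduces only the allylic bromide (without NiCl2 the iodoalkene is inert) to the trivalent allylchromium 14, which should add through its γ-carbon C7 to the aldehyde in preference to the ketone, on the face anti to the C8 side chain (trans-lactone) and through a closed Zimmerman–Traxler chair whose ring-fixed E-type allyl geometry places the C6 hydroxyl anti to C8, i.e. the (6R)-carbinol.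

Step 7
Reactants: 15 (4S,5S)-4-[(1R,2E)-1-hydroxy-3-methyl-4-oxopent-2-en-1-yl]-5-[(2Z)-3-iodo-2-methylprop-2-en-1-yl]-3-methylideneoxolan-2-one
Product: 17 (1S,2E)-1-[(2S,3R)-2-[(2Z)-3-iodo-2-methylprop-2-en-1-yl]-4-methylidene-5-oxooxolan-3-yl]-3-methyl-4-oxopent-2-en-1-yl 2-methylpropanoate, via alkoxyphosphonium isobutyrate 16 (not isolated)
Conditions: i-PrCO2H, PPh3, DIAD, toluene, −20 °C to rt
Reagents that add atoms: isobutyric acid CC(C)C(=O)O
Why: Mitsunobu esterification, in which isobutyrate should displace the C6 oxyphosphonium of 16 with SN2 inversion, so the acylation the target needs also corrects C6 from (R) to the required (S).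

Step 8
Reactants: 17 (1S,2E)-1-[(2S,3R)-2-[(2Z)-3-iodo-2-methylprop-2-en-1-yl]-4-methylidene-5-oxooxolan-3-yl]-3-methyl-4-oxopent-2-en-1-yl 2-methylpropanoate
Product: 18 (1S,2E)-1-[(2S,3R)-2-[(2Z)-3-iodo-2-methylprop-2-en-1-yl]-4-methylidene-5-oxooxolan-3-yl]-3-methyl-4-[(trimethylsilyl)oxy]penta-2,4-dien-1-yl 2-methylpropanoate
Conditions: TMSOTf, Et3N, CH2Cl2, −78 to 0 °C; used crude
Reagents that add atoms: trimethylsilyl trifluoromethanesulfonate C[Si](C)(C)OS(=O)(=O)C(F)(F)F
Why: Soft enolisation (silyl triflate and amine) of the enone can occur only at the C2 methyl group because the other α-carbon is sp2, so the cross-conjugated 2-silyloxydiene should form without touching ester or lactone.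

Step 9
Reactants: 18 (1S,2E)-1-[(2S,3R)-2-[(2Z)-3-iodo-2-methylprop-2-en-1-yl]-4-methylidene-5-oxooxolan-3-yl]-3-methyl-4-[(trimethylsilyl)oxy]penta-2,4-dien-1-yl 2-methylpropanoate
Product: 20 (1(10)Z,4E,6S,7R,8S)-6-(2-methylpropanoyloxy)-3-oxogermacra-1(10),4,11(13)-trien-12,8-olide, via tributyltin enolate 19 (not isolated)
Conditions: Pd2(dba)3 (10 mol %), P(o-tol)3 (40 mol %), Bu3SnF (1.2 equiv), toluene, 80 °C, 1 mM, syringe-pump addition
Reagents that add atoms: none
Why: Bu3SnF converts the enol silane into the tin enolate 19, zerovalent palladium inserts into the C1–I bond with retention, Sn-to-Pd transmetalation gives a C2-bound palladium enolate and reductive elimination forms C1–C2; the closest known reaction is the palladium-catalysed α-alkenylation of ketones through tributyltin enolates (enolate variant of the Migita–Kosugi–Stille coupling), here run intramolecularly. The ten-membered carbocycle is closed by cross-coupling macrocyclisation through an eleven-membered palladacycle, formally a 10-endo union of the enolate α-carbon with the alkenyl carbon, under high dilution. No stereocentre is created; the (Z)-geometry of the iodoalkene is transferred unchanged to the C1=C10 ring alkene, which later dictates the cis-epoxide, and the E-enone is not touched. The step needs C- over O-alkenylation and cyclisation over oligomerisation: methyl-ketone tin enolates couple at carbon, and the trans-fused lactone at C7/C8 together with the Z-alkene turn the two chain ends towards each other. The base-free conditions should spare the α-methylene lactone, the isobutyrate and the isomerisation-prone skipped enone, and the bulky phosphine disfavours ionisation of the allylic ester.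

Step 10
Reactants: 20 (1(10)Z,4E,6S,7R,8S)-6-(2-methylpropanoyloxy)-3-oxogermacra-1(10),4,11(13)-trien-12,8-olide
Product: 21 (1R,4E,6S,7R,8S,10S)-1,10-epoxy-6-(2-methylpropanoyloxy)-3-oxogermacra-4,11(13)-dien-12,8-olide
Conditions: DMDO, acetone, −20 °C
Reagents that add atoms: dimethyldioxirane CC1(C)OO1
Why: Neutral electrophilic epoxidation, done before C3 reduction so that C4=C5 is still a deactivated enone, should be chemoselective for the only electron-rich alkene and stereospecifically give the cis-epoxide, with the reagent expected to attack the face of the Z-alkene turned away from the ring interior in the lactone-locked conformer, setting C1 (R) and C10 (S) together.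

Step 11
Reactants: 21 (1R,4E,6S,7R,8S,10S)-1,10-epoxy-6-(2-methylpropanoyloxy)-3-oxogermacra-4,11(13)-dien-12,8-olide
Product: 22 (1R,3R,4E,6S,7R,8S,10S)-1,10-epoxy-3-hydroxy-6-(2-methylpropanoyloxy)germacra-4,11(13)-dien-12,8-olide (CNP0114243.1)
Conditions: (S)-2-methyl-CBS-oxazaborolidine (30 mol %), catecholborane, toluene, −78 °C; pH 7 buffer
Reagents that add atoms: none
Why: Corey–Bakshi–Shibata reduction, in which the (S)-oxazaborolidine–borane complex should deliver hydride 1,2 to the enone carbonyl with the branched alkenyl group (C4) as the large substituent, setting C3 as (R), while the epoxide, the esters and the methylene lactone are inert at −78 °C.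

Compound list
1 | (R)-2-vinyloxirane | C=C[C@@H]1CO1 | starting material
2 | lithium acetylide–ethylenediamine complex | [Li]C#C.NCCN | starting material
3 | (S)-hex-1-en-5-yn-3-ol | C=C[C@@H](O)CC#C | intermediate
4 | E-alkenylalane (syn-methylalumination product, O-dimethylaluminium alkoxide) | C=C[C@@H](O[Al](C)C)C/C(C)=C/[Al](C)C | intermediate
5 | chelated Z-alkenylalane (six-membered O–Al–C ring) | C=C[C@@H]1CC(C)=C[Al](C)O1 | intermediate
6 | (3S,5Z)-6-iodo-5-methylhexa-1,5-dien-3-ol | C=C[C@@H](O)C/C(C)=C\I | intermediate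
7 | 2-(bromomethyl)acrylic acid | C=C(CBr)C(=O)O | starting material
8 | O-acylisourea from 7 and DCC | C=C(CBr)C(=O)OC(=NC1CCCCC1)NC1CCCCC1 | intermediate
9 | (3S,5Z)-6-iodo-5-methylhexa-1,5-dien-3-yl 2-(bromomethyl)prop-2-enoate | C=C[C@@H](OC(=O)C(=C)CBr)C/C(C)=C\I | intermediate
10 | (5S)-3-(bromomethyl)-5-[(2Z)-3-iodo-2-methylprop-2-en-1-yl]furan-2(5H)-one | BrCC1=C[C@H](C/C(C)=C\I)OC1=O | intermediate
11 | butane-2,3-dione | CC(=O)C(C)=O | starting material
12 | (triphenylphosphoranylidene)acetaldehyde | O=CC=P(c1ccccc1)(c1ccccc1)c1ccccc1 | starting material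
13 | (2E)-3-methyl-4-oxopent-2-enal | CC(=O)/C(C)=C/C=O | intermediate
14 | allylchromium dichloride from 10 (trivalent chromium, C13-bound) | Cl[Cr](Cl)CC1=C[C@H](C/C(C)=C\I)OC1=O | intermediate
15 | (4S,5S)-4-[(1R,2E)-1-hydroxy-3-methyl-4-oxopent-2-en-1-yl]-5-[(2Z)-3-iodo-2-methylprop-2-en-1-yl]-3-methylideneoxolan-2-one | C=C1C(=O)O[C@@H](C/C(C)=C\I)[C@@H]1[C@H](O)/C=C(C)/C(C)=O | intermediate
16 | alkoxyphosphonium isobutyrate of 15 (C6–O–PPh3 cation) | C=C1C(=O)O[C@@H](C/C(C)=C\I)[C@@H]1[C@H](O[P+](c1ccccc1)(c1ccccc1)c1ccccc1)/C=C(C)/C(C)=O.CC(C)C(=O)[O-] | intermediate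
17 | (1S,2E)-1-[(2S,3R)-2-[(2Z)-3-iodo-2-methylprop-2-en-1-yl]-4-methylidene-5-oxooxolan-3-yl]-3-methyl-4-oxopent-2-en-1-yl 2-methylpropanoate | C=C1C(=O)O[C@@H](C/C(C)=C\I)[C@@H]1[C@@H](OC(=O)C(C)C)/C=C(C)/C(C)=O | intermediate
18 | trimethylsilyl enol ether of 17 (2-silyloxy-1,3-diene at C2=C3) | C=C1C(=O)O[C@@H](C/C(C)=C\I)[C@@H]1[C@@H](OC(=O)C(C)C)/C=C(C)/C(=C)O[Si](C)(C)C | intermediate
19 | tributyltin enolate of 17 | C=C1C(=O)O[C@@H](C/C(C)=C\I)[C@@H]1[C@@H](OC(=O)C(C)C)/C=C(C)/C(=C)O[Sn](CCCC)(CCCC)CCCC | intermediate
20 | (1(10)Z,4E,6S,7R,8S)-6-(2-methylpropanoyloxy)-3-oxogermacra-1(10),4,11(13)-trien-12,8-olide | C=C1C(=O)O[C@H]2C/C(C)=C\CC(=O)/C(C)=C/[C@H](OC(=O)C(C)C)[C@H]12 | intermediate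
21 | (1R,4E,6S,7R,8S,10S)-1,10-epoxy-6-(2-methylpropanoyloxy)-3-oxogermacra-4,11(13)-dien-12,8-olide | C=C1C(=O)O[C@H]2C[C@]3(C)O[C@@H]3CC(=O)/C(C)=C/[C@H](OC(=O)C(C)C)[C@H]12 | intermediate
22 | (1R,3R,4E,6S,7R,8S,10S)-1,10-epoxy-3-hydroxy-6-(2-methylpropanoyloxy)germacra-4,11(13)-dien-12,8-olide | C=C1C(=O)O[C@H]2C[C@]3(C)O[C@@H]3C[C@@H](O)/C(C)=C/[C@H](OC(=O)C(C)C)[C@H]12 | target

Total step count: 11. Longest linear sequence: 10 steps (steps 1–4 and 6–11, from 1); step 5 is a one-step side branch.

Steps most likely to fail

Step 9 (key macrocyclisation). Transmetalation within the strained ring-forming complex may be slower than intermolecular coupling (oligomers), than protodestannylation back to the methyl ketone, or than ionisation of the allylic isobutyrate by zerovalent palladium. The fallback sets out from 17 and comes back at 20. Riley oxidation of the methyl ketone (SeO2, dioxane/H2O, 60 °C) should give the α-keto aldehyde F1. An intramolecular Nozaki–Hiyama–Kishi addition of the iodoalkene to the aldehyde (CrCl2, NiCl2 1 mol %, DMSO/THF, rt, 2 mM), a ring closure well established for ten-membered germacranolide carbocycles, would form the same C1–C2 bond and give the α-hydroxy ketone F2 as a mixture of C2 epimers. SmI2 (THF/MeOH, −78 °C) would then remove the α-hydroxyl reductively to give 20.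

Step 10 (epoxidation). The facial preference rests only on ring conformation, so selectivity may be poor or reversed. The fallback sets out from 20 and comes back at 21. NBS in aqueous acetone at 0 °C should give, by anti addition, the bromohydrin F3 (bromonium on the face electrophiles prefer, water at tertiary C10 from the opposite face). Ag2O in THF then closes the epoxide with inversion at C1, placing oxygen on the face opposite to that reached by direct epoxidation.

Step 7 (inverting acylation). The activated allylic oxyphosphonium may eliminate or suffer allylic transposition, or the weakly acidic isobutyric acid may lead to acyl transfer with retention. The fallback sets out from 15 and comes back at 17. Mesylation (MsCl, Et3N, CH2Cl2, −40 °C) gives the mesylate F4, and SN2 displacement with caesium isobutyrate and 18-crown-6 in toluene inverts C6.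

Further compounds
F1 | step 9 | (1S,2E)-1-[(2S,3R)-2-[(2Z)-3-iodo-2-methylprop-2-en-1-yl]-4-methylidene-5-oxooxolan-3-yl]-3-methyl-4,5-dioxopent-2-en-1-yl 2-methylpropanoate | C=C1C(=O)O[C@@H](C/C(C)=C\I)[C@@H]1[C@@H](OC(=O)C(C)C)/C=C(C)/C(=O)C=O
F2 | step 9 | (1(10)Z,4E,6S,7R,8S)-2-hydroxy-6-(2-methylpropanoyloxy)-3-oxogermacra-1(10),4,11(13)-trien-12,8-olide (C2 epimers) | C=C1C(=O)O[C@H]2C/C(C)=C\C(O)C(=O)/C(C)=C/[C@H](OC(=O)C(C)C)[C@H]12
F3 | step 10 | (1S,4E,6S,7R,8S,10S)-1-bromo-10-hydroxy-6-(2-methylpropanoyloxy)-3-oxogermacra-4,11(13)-dien-12,8-olide | C=C1C(=O)O[C@H]2C[C@](C)(O)[C@@H](Br)CC(=O)/C(C)=C/[C@H](OC(=O)C(C)C)[C@H]12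
F4 | step 7 | (1R,2E)-1-[(2S,3R)-2-[(2Z)-3-iodo-2-methylprop-2-en-1-yl]-4-methylidene-5-oxooxolan-3-yl]-3-methyl-4-oxopent-2-en-1-yl methanesulfonate | C=C1C(=O)O[C@@H](C/C(C)=C\I)[C@@H]1[C@H](OS(C)(=O)=O)/C=C(C)/C(C)=O
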